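**Retrosynthetic overview**

1. Target 28 comes from 27 by hydrogenolysis of six benzyl ethers and one benzyl carbonate. Ring C is closed last: C4–C4a by Friedel–Crafts acylation of acid 25, O1–C2 by Mitsunobu inversion of the (S)-carbinol 23 on the O8a phenol 17.
2. The strategy rests on this feature: flavone ring F hangs by F-C2 on E1, directly beside the E6–C6 biaryl bond, whose ring A end carries O5 and O7 on both flanks. F-C2 and F-C3 are therefore carried on E1 as a slim ethynyl group (alkyne 10), F-C4 comes from carbon monoxide 13, and F-O1 with ring G from o-iodophenol 12; one carbonylative Sonogashira annulation joins them to flavone 16.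
3. C6 lies para to O8a and between O5 and O7, so ring A is locally symmetric. A MOM mark on the para oxygen of 2,4,6-trihydroxybenzaldehyde 1 fixes O1, and either free ortho position gives the same 6-aryl flavanone.
4. The E6–C6 bond is made by Suzuki coupling of ring A iodide 5 (from 1 through acid 4 and iododecarboxylation) with ring E boronate 8; the ethynyl group comes from the aldehyde of 9 by Ohira–Bestmann homologation.
5. Ring order: rings A, B, E and G are bought as benzenoids; ring F forms in step 10 and ring C in step 17.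

Key step: step 10

Assumption: the E6–C6 biaryl axis (ortho groups O5, O7, the flavone and one hydrogen) is treated as configurationally labile and not as a stereo-element, since the target is defined only at C2; intermediates may show rotamers.

**Route**

Step 1
Reactants: 1 2,4,6-trihydroxybenzaldehyde
Product: 2 2,6-dihydroxy-4-(methoxymethoxy)benzaldehyde
Conditions: MOMCl (1.05 equiv), iPr2NEt, THF, 0 °C
Reagents that add atoms: chloromethyl methyl ether, COCCl
Why: Williamson-type O-alkylation should go first at the 4-hydroxyl, the most acidic one and the only one not held in a hydrogen bond to the formyl group, so one equivalent at 0 °C should mark the future O8a.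

Step 2
Reactants: 2 2,6-dihydroxy-4-(methoxymethoxy)benzaldehyde
Product: 3 2,6-bis(benzyloxy)-4-(methoxymethoxy)benzaldehyde
Conditions: BnBr (2.4 equiv), K2CO3, DMF, 60 °C
Reagents that add atoms: benzyl bromide, BrCc1ccccc1
Why: Williamson benzylation under forcing carbonate/DMF conditions should alkylate both hydrogen-bonded ortho hydroxyls (future O5 and O7), the MOM acetal being stable to base.

Step 3
Reactants: 3 2,6-bis(benzyloxy)-4-(methoxymethoxy)benzaldehyde
Product: 4 2,6-bis(benzyloxy)-4-(methoxymethoxy)benzoic acid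
Conditions: NaClO2, NaH2PO4, 2-methyl-2-butene, t-BuOH/THF/H2O, rt
Reagents that add atoms: sodium chlorite, [Na+].[O-]Cl=O
Why: Pinnick oxidation should convert the hindered, electron-rich aldehyde to the acid at a buffered pH that the MOM acetal tolerates, with 2-methyl-2-butene removing the hypochlorite that could chlorinate ring A.

Step 4
Reactants: 4 2,6-bis(benzyloxy)-4-(methoxymethoxy)benzoic acid
Product: 5 1,3-bis(benzyloxy)-2-iodo-5-(methoxymethoxy)benzene
Conditions: I2, K3PO4, MeCN, 100 °C (sealed tube)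
Reagents that add atoms: iodine, II
Why: Metal-free decarboxylative ipso-iodination (a Hunsdiecker-type iododecarboxylation) is known for 2,6-dialkoxybenzoic acids, whose twisted electron-rich carboxylates lose CO2 readily, and it should place iodine exactly on the future C6.

Step 5
Reactants: 6 3,4-bis(benzyloxy)benzaldehyde
Product: 7 4,5-bis(benzyloxy)-2-bromobenzaldehyde
Conditions: Br2, NaOAc, AcOH, rt
Reagents that add atoms: bromine, BrBr
Why: Electrophilic aromatic bromination should go para to the 3-benzyloxy group and ortho to the formyl group, as with veratraldehyde, the acetate buffer keeping HBr from cleaving the benzyl ethers.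

Step 6
Reactants: 7 4,5-bis(benzyloxy)-2-bromobenzaldehyde
Product: 8 4,5-bis(benzyloxy)-2-(4,4,5,5-tetramethyl-1,3,2-dioxaborolan-2-yl)benzaldehyde
Conditions: B2pin2, PdCl2(dppf) (3 mol%), KOAc, 1,4-dioxane, 90 °C
Reagents that add atoms: bis(pinacolato)diboron, CC1(C)OB(OC1(C)C)B1OC(C)(C)C(C)(C)O1
Why: Miyaura borylation of the aryl bromide tolerates the free aldehyde and should give the boronate that becomes E6.

Step 7
Reactants: 5 1,3-bis(benzyloxy)-2-iodo-5-(methoxymethoxy)benzene; 8 4,5-bis(benzyloxy)-2-(4,4,5,5-tetramethyl-1,3,2-dioxaborolan-2-yl)benzaldehyde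
Product: 9 4,5-bis(benzyloxy)-2-[2,6-bis(benzyloxy)-4-(methoxymethoxy)phenyl]benzaldehyde
Conditions: Pd(OAc)2 (5 mol%), SPhos (10 mol%), K3PO4, toluene/H2O (10:1), 90 °C
Reagents that add atoms: none
Why: Suzuki–Miyaura coupling with a bulky dialkylbiarylphosphine is established for di-ortho-alkoxy aryl halides and ortho-substituted boronates, and ring A is made the halide because 2,6-dialkoxyaryl boron reagents protodeboronate easily.

Step 8
Reactants: 9 4,5-bis(benzyloxy)-2-[2,6-bis(benzyloxy)-4-(methoxymethoxy)phenyl]benzaldehyde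
Product: 10 2',6',4,5-tetrakis(benzyloxy)-2-ethynyl-4'-(methoxymethoxy)biphenyl
Conditions: dimethyl (1-diazo-2-oxopropyl)phosphonate, K2CO3, MeOH/THF, rt
Reagents that add atoms: dimethyl (1-diazo-2-oxopropyl)phosphonate, CC(=O)C(=[N+]=[N-])P(=O)(OC)OC
Why: Seyferth–Gilbert homologation with the Ohira–Bestmann reagent should convert the non-enolisable aryl aldehyde into the terminal alkyne under carbonate/methanol conditions that leave benzyl and MOM ethers alone.

Step 9
Reactants: 11 3,5-bis(benzyloxy)phenol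
Product: 12 3,5-bis(benzyloxy)-2-iodophenol
Conditions: NIS (1.0 equiv), CH2Cl2, −20 to 0 °C, dark
Reagents that add atoms: N-iodosuccinimide, O=C1CCC(=O)N1I
Why: Electrophilic iodination of the phenol should favour the two equivalent positions ortho to the hydroxyl (each flanked by the small OH and one OBn) over the position between the two benzyloxy groups, one equivalent at low temperature limiting di-iodination, and the minor 4-iodo isomer is to be removed by chromatography.

Step 10
Reactants: 10 2',6',4,5-tetrakis(benzyloxy)-2-ethynyl-4'-(methoxymethoxy)biphenyl; 12 3,5-bis(benzyloxy)-2-iodophenol; 13 carbon monoxide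
Product: 16 5,7-bis(benzyloxy)-2-{4,5-bis(benzyloxy)-2-[2,6-bis(benzyloxy)-4-(methoxymethoxy)phenyl]phenyl}-4H-chromen-4-one, via o-hydroxyaryl ynone 14 (not isolated), via diethylamino enaminone 15 (not isolated)
Conditions: PdCl2(PPh3)2 (5 mol%), CO (5 bar), Et2NH/DMF (1:1), 90 °C
Reagents that add atoms: diethylamine, CCNCC (its atoms stay only in intermediate 15)
Why: The divalent palladium precatalyst is reduced in situ to zerovalent palladium, which adds oxidatively to the C–I bond of 12; CO inserts into the aryl–palladium bond, and amine-assisted transfer of the acetylide of 10 followed by reductive elimination gives ynone 14 (bonds F-C4a–F-C4 and F-C4–F-C3). Diethylamine then adds to 14 in conjugate fashion to give enaminone 15, and the neighbouring phenol oxygen attacks the amine-bearing carbon and expels diethylamine, which forms F-O1–F-C2. The closest known reaction type is the carbonylative Sonogashira annulation of o-iodophenols with terminal aryl alkynes to flavones in a secondary amine. Ring F closes in the 6-endo mode (6-endo-trig addition–elimination on the enaminone), and no stereocentre is formed. The step needs CO insertion to outrun direct alkynylation, which CO pressure and the readily migrating electron-rich aryl group favour, and it needs 6-endo closure to outrun the 5-exo path to the aurone, which the enaminone route secures. Iodine between OH and OBn in 12 fixes the 5,7-dioxygenation of ring G, and the rod-shaped alkyne on E1 is the substituent least likely to clash with the O5 and O7 benzyl ethers across the E6–C6 bond.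

Step 11
Reactants: 16 5,7-bis(benzyloxy)-2-{4,5-bis(benzyloxy)-2-[2,6-bis(benzyloxy)-4-(methoxymethoxy)phenyl]phenyl}-4H-chromen-4-one
Product: 17 5,7-bis(benzyloxy)-2-{4,5-bis(benzyloxy)-2-[2,6-bis(benzyloxy)-4-hydroxyphenyl]phenyl}-4H-chromen-4-one
Conditions: conc. HCl (cat.), MeOH/THF (1:1), 45 °C
Reagents that add atoms: none
Why: Acid-catalysed acetal exchange with methanol should remove only the MOM group, since aryl benzyl ethers and the flavone are stable to dilute HCl at this temperature, and this frees the O8a phenol.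

Step 12
Reactants: 18 4-hydroxybenzoic acid
Product: 19 4-{[(benzyloxy)carbonyl]oxy}benzoic acid
Conditions: CbzCl, 1 M NaOH aq, 0 °C; then 1 M HCl
Reagents that add atoms: benzyl chloroformate, O=C(Cl)OCc1ccccc1
Why: Schotten–Baumann acylation of the phenoxide gives the aryl benzyl carbonate, an electron-withdrawing mask for the ring B oxygen that hydrogenolysis removes later, while any mixed anhydride formed at the carboxylate hydrolyses back in the aqueous base.

Step 13
Reactants: 19 4-{[(benzyloxy)carbonyl]oxy}benzoic acid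
Product: 22 tert-butyl 3-(4-{[(benzyloxy)carbonyl]oxy}phenyl)-3-oxopropanoate, via acid chloride 20 (not isolated), via acyl Meldrum's acid 21 (not isolated)
Conditions: (COCl)2, cat. DMF, CH2Cl2, rt; Meldrum's acid, pyridine, CH2Cl2, 0 °C to rt; t-BuOH, toluene, 85 °C
Reagents that add atoms: Meldrum's acid, CC1(C)OC(=O)CC(=O)O1; tert-butanol, CC(C)(C)O; oxalyl chloride, O=C(Cl)C(=O)Cl (chlorine stays only in intermediate 20)
Why: In this Oikawa–Yonemitsu beta-keto ester synthesis the acid chloride C-acylates Meldrum's acid and the adduct, heated with tert-butanol, loses acetone and CO2 through an acylketene, all under conditions mild enough for the aryl carbonate.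

Step 14
Reactants: 22 tert-butyl 3-(4-{[(benzyloxy)carbonyl]oxy}phenyl)-3-oxopropanoate
Product: 23 tert-butyl (3S)-3-(4-{[(benzyloxy)carbonyl]oxy}phenyl)-3-hydroxypropanoate
Conditions: RuCl(p-cymene)[(S,S)-TsDPEN] (1 mol%), HCO2H/Et3N (5:2), EtOAc, rt
Reagents that add atoms: none
Why: Noyori asymmetric transfer hydrogenation of the aryl ketone with the (S,S)-TsDPEN ruthenium catalyst should deliver hydride to the same face as for acetophenone and benzoylacetates, giving the (S)-carbinol that becomes C2 after one inversion, without touching the benzyl carbonate or the tert-butyl ester.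

Step 15
Reactants: 17 5,7-bis(benzyloxy)-2-{4,5-bis(benzyloxy)-2-[2,6-bis(benzyloxy)-4-hydroxyphenyl]phenyl}-4H-chromen-4-one; 23 tert-butyl (3S)-3-(4-{[(benzyloxy)carbonyl]oxy}phenyl)-3-hydroxypropanoate
Product: 24 tert-butyl (3R)-3-(4-{[(benzyloxy)carbonyl]oxy}phenyl)-3-(3,5-bis(benzyloxy)-4-{4,5-bis(benzyloxy)-2-[5,7-bis(benzyloxy)-4-oxo-4H-chromen-2-yl]phenyl}phenoxy)propanoate
Conditions: PPh3, DIAD, THF, 0 °C to rt
Reagents that add atoms: none
Why: Mitsunobu etherification of the unhindered O8a phenol proceeds by SN2 displacement of the oxyphosphonium with inversion, turning the (S)-carbinol into the (R)-aryl ether that is C2 of the flavanone, the carbonate on ring B disfavouring ionisation of the benzylic centre and hence racemisation.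

Step 16
Reactants: 24 tert-butyl (3R)-3-(4-{[(benzyloxy)carbonyl]oxy}phenyl)-3-(3,5-bis(benzyloxy)-4-{4,5-bis(benzyloxy)-2-[5,7-bis(benzyloxy)-4-oxo-4H-chromen-2-yl]phenyl}phenoxy)propanoate
Product: 25 (3R)-3-(4-{[(benzyloxy)carbonyl]oxy}phenyl)-3-(3,5-bis(benzyloxy)-4-{4,5-bis(benzyloxy)-2-[5,7-bis(benzyloxy)-4-oxo-4H-chromen-2-yl]phenyl}phenoxy)propanoic acid
Conditions: TFA/CH2Cl2 (1:4), 0 °C to rt
Reagents that add atoms: none
Why: Acidolysis of the tert-butyl ester frees the acid without base, so the beta-aryloxy acid cannot undergo retro-oxa-Michael elimination, while benzyl ethers, the benzyl carbonate and the deactivated benzylic C2–O bond should survive dilute TFA.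

Step 17
Reactants: 25 (3R)-3-(4-{[(benzyloxy)carbonyl]oxy}phenyl)-3-(3,5-bis(benzyloxy)-4-{4,5-bis(benzyloxy)-2-[5,7-bis(benzyloxy)-4-oxo-4H-chromen-2-yl]phenyl}phenoxy)propanoic acid
Product: 27 (2R)-5,7-bis(benzyloxy)-2-(4-{[(benzyloxy)carbonyl]oxy}phenyl)-6-{4,5-bis(benzyloxy)-2-[5,7-bis(benzyloxy)-4-oxo-4H-chromen-2-yl]phenyl}-2,3-dihydro-4H-chromen-4-one, via mixed trifluoroacetic anhydride 26 (not isolated)
Conditions: TFAA (3 equiv), CH2Cl2, 0 °C to rt
Reagents that add atoms: trifluoroacetic anhydride, O=C(OC(=O)C(F)(F)F)C(F)(F)F (trifluoroacetyl group stays only in intermediate 26)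
Why: Intramolecular Friedel–Crafts acylation through the mixed anhydride closes ring C by forming C4–C4a on the phloroglucinol-type ring A, whose two free positions ortho to O1 are equivalent by local symmetry so that only the 6-aryl flavanone can form, and C2 takes no part.

Step 18
Reactants: 27 (2R)-5,7-bis(benzyloxy)-2-(4-{[(benzyloxy)carbonyl]oxy}phenyl)-6-{4,5-bis(benzyloxy)-2-[5,7-bis(benzyloxy)-4-oxo-4H-chromen-2-yl]phenyl}-2,3-dihydro-4H-chromen-4-one
Product: 28 (2R)-6-[2-(5,7-dihydroxy-4-oxo-4H-chromen-2-yl)-4,5-dihydroxyphenyl]-5,7-dihydroxy-2-(4-hydroxyphenyl)-2,3-dihydro-4H-chromen-4-one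
Conditions: H2 (1 atm), 10% Pd/C, THF/MeOH (1:1), rt
Reagents that add atoms: none
Why: Catalytic hydrogenolysis over palladium on carbon cleaves the six benzyl ethers and the benzyl carbonate (which then loses CO2) under neutral conditions that should leave the flavone C2=C3 bond, both ketones and the C2 stereocentre untouched if the reaction is stopped once hydrogen uptake ceases.

**Compound list**

1 | 2,4,6-trihydroxybenzaldehyde | O=Cc1c(O)cc(O)cc1O | starting material
2 | 2,6-dihydroxy-4-(methoxymethoxy)benzaldehyde | O=Cc1c(O)cc(OCOC)cc1O | intermediate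
3 | 2,6-bis(benzyloxy)-4-(methoxymethoxy)benzaldehyde | O=Cc1c(OCc2ccccc2)cc(OCOC)cc1OCc1ccccc1 | intermediate
4 | 2,6-bis(benzyloxy)-4-(methoxymethoxy)benzoic acid | OC(=O)c1c(OCc2ccccc2)cc(OCOC)cc1OCc1ccccc1 | intermediate
5 | 1,3-bis(benzyloxy)-2-iodo-5-(methoxymethoxy)benzene | COCOc1cc(OCc2ccccc2)c(I)c(OCc2ccccc2)c1 | intermediate
6 | 3,4-bis(benzyloxy)benzaldehyde | O=Cc1ccc(OCc2ccccc2)c(OCc2ccccc2)c1 | starting material
7 | 4,5-bis(benzyloxy)-2-bromobenzaldehyde | O=Cc1cc(OCc2ccccc2)c(OCc2ccccc2)cc1Br | intermediate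
8 | 4,5-bis(benzyloxy)-2-(4,4,5,5-tetramethyl-1,3,2-dioxaborolan-2-yl)benzaldehyde | O=Cc1cc(OCc2ccccc2)c(OCc2ccccc2)cc1B1OC(C)(C)C(C)(C)O1 | intermediate
9 | 4,5-bis(benzyloxy)-2-[2,6-bis(benzyloxy)-4-(methoxymethoxy)phenyl]benzaldehyde | O=Cc1cc(OCc2ccccc2)c(OCc2ccccc2)cc1-c1c(OCc2ccccc2)cc(OCOC)cc1OCc1ccccc1 | intermediate
10 | 2',6',4,5-tetrakis(benzyloxy)-2-ethynyl-4'-(methoxymethoxy)biphenyl | C#Cc1cc(OCc2ccccc2)c(OCc2ccccc2)cc1-c1c(OCc2ccccc2)cc(OCOC)cc1OCc1ccccc1 | intermediate
11 | 3,5-bis(benzyloxy)phenol | Oc1cc(OCc2ccccc2)cc(OCc2ccccc2)c1 | starting material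
12 | 3,5-bis(benzyloxy)-2-iodophenol | Oc1cc(OCc2ccccc2)cc(OCc2ccccc2)c1I | intermediate
13 | carbon monoxide | [C-]#[O+] | starting material
14 | 1-[2,4-bis(benzyloxy)-6-hydroxyphenyl]-3-{4,5-bis(benzyloxy)-2-[2,6-bis(benzyloxy)-4-(methoxymethoxy)phenyl]phenyl}prop-2-yn-1-one | Oc1cc(OCc2ccccc2)cc(OCc2ccccc2)c1C(=O)C#Cc1cc(OCc2ccccc2)c(OCc2ccccc2)cc1-c1c(OCc2ccccc2)cc(OCOC)cc1OCc1ccccc1 | intermediate
15 | (2E)-1-[2,4-bis(benzyloxy)-6-hydroxyphenyl]-3-{4,5-bis(benzyloxy)-2-[2,6-bis(benzyloxy)-4-(methoxymethoxy)phenyl]phenyl}-3-(diethylamino)prop-2-en-1-one | Oc1cc(OCc2ccccc2)cc(OCc2ccccc2)c1C(=O)/C=C(/N(CC)CC)c1cc(OCc2ccccc2)c(OCc2ccccc2)cc1-c1c(OCc2ccccc2)cc(OCOC)cc1OCc1ccccc1 | intermediate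
16 | 5,7-bis(benzyloxy)-2-{4,5-bis(benzyloxy)-2-[2,6-bis(benzyloxy)-4-(methoxymethoxy)phenyl]phenyl}-4H-chromen-4-one | COCOc1cc(OCc2ccccc2)c(c(OCc2ccccc2)c1)-c1cc(OCc2ccccc2)c(OCc2ccccc2)cc1-c1cc(=O)c2c(OCc3ccccc3)cc(OCc3ccccc3)cc2o1 | intermediate
17 | 5,7-bis(benzyloxy)-2-{4,5-bis(benzyloxy)-2-[2,6-bis(benzyloxy)-4-hydroxyphenyl]phenyl}-4H-chromen-4-one | Oc1cc(OCc2ccccc2)c(c(OCc2ccccc2)c1)-c1cc(OCc2ccccc2)c(OCc2ccccc2)cc1-c1cc(=O)c2c(OCc3ccccc3)cc(OCc3ccccc3)cc2o1 | intermediate
18 | 4-hydroxybenzoic acid | OC(=O)c1ccc(O)cc1 | starting material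
19 | 4-{[(benzyloxy)carbonyl]oxy}benzoic acid | OC(=O)c1ccc(OC(=O)OCc2ccccc2)cc1 | intermediate
20 | 4-{[(benzyloxy)carbonyl]oxy}benzoyl chloride | ClC(=O)c1ccc(OC(=O)OCc2ccccc2)cc1 | intermediate
21 | benzyl 4-[(2,2-dimethyl-4,6-dioxo-1,3-dioxan-5-ylidene)(hydroxy)methyl]phenyl carbonate | CC1(C)OC(=O)C(=C(O)c2ccc(OC(=O)OCc3ccccc3)cc2)C(=O)O1 | intermediate
22 | tert-butyl 3-(4-{[(benzyloxy)carbonyl]oxy}phenyl)-3-oxopropanoate | CC(C)(C)OC(=O)CC(=O)c1ccc(OC(=O)OCc2ccccc2)cc1 | intermediate
23 | tert-butyl (3S)-3-(4-{[(benzyloxy)carbonyl]oxy}phenyl)-3-hydroxypropanoate | CC(C)(C)OC(=O)C[C@H](O)c1ccc(OC(=O)OCc2ccccc2)cc1 | intermediate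
24 | tert-butyl (3R)-3-(4-{[(benzyloxy)carbonyl]oxy}phenyl)-3-(3,5-bis(benzyloxy)-4-{4,5-bis(benzyloxy)-2-[5,7-bis(benzyloxy)-4-oxo-4H-chromen-2-yl]phenyl}phenoxy)propanoate | CC(C)(C)OC(=O)C[C@@H](Oc1cc(OCc2ccccc2)c(c(OCc2ccccc2)c1)-c1cc(OCc2ccccc2)c(OCc2ccccc2)cc1-c1cc(=O)c2c(OCc3ccccc3)cc(OCc3ccccc3)cc2o1)c1ccc(OC(=O)OCc2ccccc2)cc1 | intermediate
25 | (3R)-3-(4-{[(benzyloxy)carbonyl]oxy}phenyl)-3-(3,5-bis(benzyloxy)-4-{4,5-bis(benzyloxy)-2-[5,7-bis(benzyloxy)-4-oxo-4H-chromen-2-yl]phenyl}phenoxy)propanoic acid | OC(=O)C[C@@H](Oc1cc(OCc2ccccc2)c(c(OCc2ccccc2)c1)-c1cc(OCc2ccccc2)c(OCc2ccccc2)cc1-c1cc(=O)c2c(OCc3ccccc3)cc(OCc3ccccc3)cc2o1)c1ccc(OC(=O)OCc2ccccc2)cc1 | intermediate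
26 | mixed anhydride of acid 25 with trifluoroacetic acid, (3R) | FC(F)(F)C(=O)OC(=O)C[C@@H](Oc1cc(OCc2ccccc2)c(c(OCc2ccccc2)c1)-c1cc(OCc2ccccc2)c(OCc2ccccc2)cc1-c1cc(=O)c2c(OCc3ccccc3)cc(OCc3ccccc3)cc2o1)c1ccc(OC(=O)OCc2ccccc2)cc1 | intermediate
27 | (2R)-5,7-bis(benzyloxy)-2-(4-{[(benzyloxy)carbonyl]oxy}phenyl)-6-{4,5-bis(benzyloxy)-2-[5,7-bis(benzyloxy)-4-oxo-4H-chromen-2-yl]phenyl}-2,3-dihydro-4H-chromen-4-one | O=C1C[C@H](c2ccc(OC(=O)OCc3ccccc3)cc2)Oc2cc(OCc3ccccc3)c(-c3cc(OCc4ccccc4)c(OCc4ccccc4)cc3-c3cc(=O)c4c(OCc5ccccc5)cc(OCc5ccccc5)cc4o3)c(OCc3ccccc3)c21 | intermediate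
28 | (2R)-6-[2-(5,7-dihydroxy-4-oxo-4H-chromen-2-yl)-4,5-dihydroxyphenyl]-5,7-dihydroxy-2-(4-hydroxyphenyl)-2,3-dihydro-4H-chromen-4-one (CNP0168406.2) | O=C1C[C@H](c2ccc(O)cc2)Oc2cc(O)c(-c3cc(O)c(O)cc3-c3cc(=O)c4c(O)cc(O)cc4o3)c(O)c21 | target

**Step count**

Total: 18 steps. Longest linear sequence: 12 steps (1 to 28 through steps 1, 2, 3, 4, 7, 8, 10, 11, 15, 16, 17, 18).

**Steps most likely to fail**

1. Step 10 (carbonylative annulation). Oxidative addition into the electron-rich, ortho-disubstituted iodophenol may be slow enough for protodeiodination to compete. The aryl–palladium species may couple with the alkyne before taking up CO, which would lead to a 2-arylbenzofuran. Diethylamine may intercept the aroyl–palladium species by aminocarbonylation. Masking the phenol of 12 as its acetate is a possible adjustment at the level of conditions. The fallback replaces the three-component coupling by an acetylide acylation and sets out from alkyne 10. 2,4,6-Trihydroxybenzoic acid is condensed with acetone (TFAA, TFA) to 5,7-dihydroxy-2,2-dimethyl-4H-1,3-benzodioxin-4-one F1, which is benzylated (BnBr, K2CO3, DMF, 60 °C) to 5,7-bis(benzyloxy)-2,2-dimethyl-4H-1,3-benzodioxin-4-one F2. Alkyne 10 is deprotonated with n-BuLi in THF at −78 °C to the lithium acetylide of 10 F3, which is added to F2. The tetrahedral adduct should collapse on warming with loss of acetone to give the o-hydroxyaryl ynone 14, here isolated, the liberated phenoxide protecting the ketone from a second addition. Heating 14 with Et2NH in EtOH at 60 °C should then give, through enaminone 15, flavone 16, where the fallback rejoins the route.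

2. Step 15 (Mitsunobu etherification). The activated beta-hydroxy ester may lose the oxyphosphonium group by elimination to the cinnamate instead of being displaced, and partial ionisation at the benzylic centre would erode the enantiomeric purity. The fallback removes the acidifying ester from the electrophile and sets out from phenol 17. 4-Hydroxybenzaldehyde is acylated (CbzCl, Et3N, CH2Cl2) to benzyl 4-formylphenyl carbonate F4. Brown allylation of F4 (B-allyldiisopinocampheylborane, the enantiomer that delivers the (S)-carbinol, Et2O, −78 °C, ethanolamine work-up to spare the carbonate) gives benzyl 4-[(1S)-1-hydroxybut-3-en-1-yl]phenyl carbonate F5. Mitsunobu coupling of F5 with 17 (PPh3, DIAD, THF) should give with inversion benzyl 4-[(1R)-1-(3,5-bis(benzyloxy)-4-{4,5-bis(benzyloxy)-2-[5,7-bis(benzyloxy)-4-oxo-4H-chromen-2-yl]phenyl}phenoxy)but-3-en-1-yl]phenyl carbonate F6. Oxidative cleavage of the terminal alkene (OsO4 cat., NaIO4, 2,6-lutidine, dioxane/H2O) gives (3R)-3-(4-{[(benzyloxy)carbonyl]oxy}phenyl)-3-(3,5-bis(benzyloxy)-4-{4,5-bis(benzyloxy)-2-[5,7-bis(benzyloxy)-4-oxo-4H-chromen-2-yl]phenyl}phenoxy)propanal F7. Pinnick oxidation of F7 (NaClO2, NaH2PO4, 2-methyl-2-butene) gives acid 25, where the fallback rejoins the route before step 17.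

3. Step 7 (Suzuki coupling). The ortho-formyl boronate may protodeboronate in the aqueous base faster than it transmetalates, and oxidative addition into the electron-rich, di-ortho-substituted iodide may be slow, so that the tri-ortho-substituted biaryl forms poorly. The fallback reverses the roles of the partners in a Negishi coupling and sets out from iodide 5 and bromide 7, without boronate 8. Iodine–magnesium exchange on 5 (iPrMgCl·LiCl, THF, −20 to 0 °C) gives [2,6-bis(benzyloxy)-4-(methoxymethoxy)phenyl]magnesium chloride F8. Transmetalation with ZnCl2 gives [2,6-bis(benzyloxy)-4-(methoxymethoxy)phenyl]zinc chloride F9, which tolerates the aldehyde of 7. Coupling of F9 with 7 (Pd(OAc)2, SPhos, THF, 50 °C) should give biaryl aldehyde 9, where the fallback rejoins the route before step 8.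

**Further compounds**

F1 | step 10 | 5,7-dihydroxy-2,2-dimethyl-4H-1,3-benzodioxin-4-one | CC1(C)OC(=O)c2c(O)cc(O)cc2O1
F2 | step 10 | 5,7-bis(benzyloxy)-2,2-dimethyl-4H-1,3-benzodioxin-4-one | CC1(C)OC(=O)c2c(OCc3ccccc3)cc(OCc3ccccc3)cc2O1
F3 | step 10 | lithium acetylide of 10 | [Li]C#Cc1cc(OCc2ccccc2)c(OCc2ccccc2)cc1-c1c(OCc2ccccc2)cc(OCOC)cc1OCc1ccccc1
F4 | step 15 | benzyl 4-formylphenyl carbonate | O=Cc1ccc(OC(=O)OCc2ccccc2)cc1
F5 | step 15 | benzyl 4-[(1S)-1-hydroxybut-3-en-1-yl]phenyl carbonate | C=CC[C@H](O)c1ccc(OC(=O)OCc2ccccc2)cc1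
F6 | step 15 | benzyl 4-[(1R)-1-(3,5-bis(benzyloxy)-4-{4,5-bis(benzyloxy)-2-[5,7-bis(benzyloxy)-4-oxo-4H-chromen-2-yl]phenyl}phenoxy)but-3-en-1-yl]phenyl carbonate | C=CC[C@@H](Oc1cc(OCc2ccccc2)c(c(OCc2ccccc2)c1)-c1cc(OCc2ccccc2)c(OCc2ccccc2)cc1-c1cc(=O)c2c(OCc3ccccc3)cc(OCc3ccccc3)cc2o1)c1ccc(OC(=O)OCc2ccccc2)cc1
F7 | step 15 | (3R)-3-(4-{[(benzyloxy)carbonyl]oxy}phenyl)-3-(3,5-bis(benzyloxy)-4-{4,5-bis(benzyloxy)-2-[5,7-bis(benzyloxy)-4-oxo-4H-chromen-2-yl]phenyl}phenoxy)propanal | O=CC[C@@H](Oc1cc(OCc2ccccc2)c(c(OCc2ccccc2)c1)-c1cc(OCc2ccccc2)c(OCc2ccccc2)cc1-c1cc(=O)c2c(OCc3ccccc3)cc(OCc3ccccc3)cc2o1)c1ccc(OC(=O)OCc2ccccc2)cc1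
F8 | step 7 | [2,6-bis(benzyloxy)-4-(methoxymethoxy)phenyl]magnesium chloride | COCOc1cc(OCc2ccccc2)c([Mg]Cl)c(OCc2ccccc2)c1
F9 | step 7 | [2,6-bis(benzyloxy)-4-(methoxymethoxy)phenyl]zinc chloride | COCOc1cc(OCc2ccccc2)c([Zn]Cl)c(OCc2ccccc2)c1
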